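## Retrosynthetic overview
1. Key step: target **8** is cut at the Ar1–C1 bond, and the C3 ketone is traced back to a carbinol. This gives a Heck arylation/redox isomerisation of bis-allylic alcohol **6** with 4-iodoguaiacol **7**. The usual C4=C5 aldol/HWE (zingerone + aldehyde) is deliberately avoided.
2. **6** is cut at C2–C3 to vinylmagnesium bromide **5** and (E)-enal **4**.
3. **4** is cut at C6–C7 to commercial 1-(TMSO)butadiene **3** and the syringyl quinone-methide cation released from syringyl alcohol **1**. This γ-selective vinylogous Mukaiyama benzylation sets the E-alkene.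
4. No rings are formed. Both arenes are purchased, and the only protection is a transient TMS group that is lost in the work-up of Step 2.
5. Assumption: the target has no stereocentre, so "single enantiomer" is taken to mean the single (E)-C4=C5 isomer.

## Route

**Step 1**
Reactants: **1**, 4-(hydroxymethyl)-2,6-dimethoxyphenol (syringyl alcohol)
Product: **2**, bis-TMS ether of **1** ([3,5-dimethoxy-4-(trimethylsilyloxy)benzyl]oxy-trimethylsilane)
Conditions: HMDS (1.5 equiv), TMSCl (2 mol %), CH2Cl2, 40 °C, 2 h; evaporate and use crude
Reagents that add atoms: hexamethyldisilazane, C[Si](C)(C)N[Si](C)(C)C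
Why: Standard O-silylation of the phenol and the benzylic alcohol gives only volatile by-products (NH3, excess HMDS), so no amine salt is left to poison the Lewis acid in Step 2.

**Step 2**
Reactants: **2**, bis-TMS syringyl alcohol; **3**, (E)-1-(trimethylsilyloxy)buta-1,3-diene (the commercial E/Z mixture is acceptable)
Product: **4**, (E)-5-(4-hydroxy-3,5-dimethoxyphenyl)pent-2-enal
Conditions: **3** (1.5 equiv), TMSOTf (10 mol %), 2,6-di-tert-butylpyridine (5 mol %), CH2Cl2, −78 → −30 °C, slow addition of **2**; then 1 M HCl/THF, 0 °C, 15 min
Reagents that add atoms: none beyond reactant **3**, C=C/C=C/O[Si](C)(C)C, which supplies C3–C6 and the carbonyl O (TMSOTf is catalytic; the work-up adds only H)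
Why: Proposed new method: TMSOTf removes the benzylic OTMS group as (TMS)2O to give the O-silylated syringyl p-quinone methide (a vinylogous oxocarbenium ion), which the much more nucleophilic silyl dienol ether attacks at its unhindered γ-terminus through the s-trans conformer, so that silyl loss regenerates TMSOTf and delivers the E-enal, with any Z isomer equilibrating to E in the acidic work-up that also cleaves the aryl TMS ether; the closest known reaction types are the γ-selective vinylogous Mukaiyama reaction of **3** with acetals, the ZnBr2-catalysed benzylation of silyl (di)enol ethers with SN1-active benzyl halides, and Lewis-acid 1,6-additions of silyl nucleophiles to p-quinone methides.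

**Step 3**
Reactants: **4**, (E)-enal; **5**, vinylmagnesium bromide
Product: **6**, (E)-7-(4-hydroxy-3,5-dimethoxyphenyl)hepta-1,4-dien-3-ol (racemic at C3, E at C4=C5)
Conditions: **5** (2.3 equiv, 1 M in THF), THF, −78 → 0 °C; sat. aq NH4Cl; Et3N-deactivated SiO2
Reagents that add atoms: vinylmagnesium bromide, C=C[Mg]Br
Why: In this Grignard 1,2-addition to an enal the first equivalent only deprotonates the phenol and the second adds to C=O, the E-alkene is untouched, and the new carbinol centre is deliberately racemic because Step 4 destroys it.

**Step 4 (key step)**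
Reactants: **6**, (E)-bis-allylic alcohol; **7**, 4-iodo-2-methoxyphenol
Product: **8**, (E)-1-(4-hydroxy-3-methoxyphenyl)-7-(4-hydroxy-3,5-dimethoxyphenyl)hept-4-en-3-one (target)
Conditions: **7** (1.1 equiv), Pd(OAc)2 (5 mol %), n-Bu4NCl (1 equiv), NaHCO3 (2.5 equiv), degassed DMF, 50 °C
Reagents that add atoms: 4-iodo-2-methoxyphenol, COc1cc(I)ccc1O
Why: In this Mizoroki–Heck arylation of a secondary allylic alcohol with in-situ redox isomerisation (Jeffery conditions), ArPdI inserts into the monosubstituted C1=C2 alkene with aryl going to C1, β-hydride elimination of the doubly allylic C3–H gives a 2-hydroxydiene that tautomerises to the ketone and erases the carbinol centre, the slower 1,2-disubstituted E-C4=C5 alkene is left in place as the thermodynamically preferred E-enone, and free phenols are tolerated just as in the known synthesis of 4-(hydroxyaryl)butan-2-ones from halophenols and but-3-en-2-ol.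

## Compound list
1 | 4-(hydroxymethyl)-2,6-dimethoxyphenol (syringyl alcohol) | OCc1cc(OC)c(O)c(OC)c1 | starting material
2 | bis-TMS ether of syringyl alcohol | COc1cc(CO[Si](C)(C)C)cc(OC)c1O[Si](C)(C)C | intermediate
3 | (E)-1-(trimethylsilyloxy)buta-1,3-diene | C=C/C=C/O[Si](C)(C)C | starting material
4 | (E)-5-(4-hydroxy-3,5-dimethoxyphenyl)pent-2-enal | O=C/C=C/CCc1cc(OC)c(O)c(OC)c1 | intermediate
5 | vinylmagnesium bromide | C=C[Mg]Br | starting material
6 | (E)-7-(4-hydroxy-3,5-dimethoxyphenyl)hepta-1,4-dien-3-ol (racemic C3) | C=CC(O)/C=C/CCc1cc(OC)c(O)c(OC)c1 | intermediate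
7 | 4-iodo-2-methoxyphenol | COc1cc(I)ccc1O | starting material
8 | (E)-1-(4-hydroxy-3-methoxyphenyl)-7-(4-hydroxy-3,5-dimethoxyphenyl)hept-4-en-3-one | COc1cc(CCC(=O)/C=C/CCc2cc(OC)c(O)c(OC)c2)ccc1O | target

## Summary
Total step count: 4. Longest linear sequence: 4.

Steps most likely to fail, with fallbacks:
1. **Step 2.**
   - Failure modes: sluggish ionisation of a primary benzylic silyl ether, Friedel–Crafts self-oligomerisation of the cation, or α-attack by the diene.
   - Fallback: abandon the cation. Convert **1** to 4-(TBSO)-3,5-dimethoxybenzyl bromide and couple it with allylMgBr (SN2, Cu-catalysed) to give the 4-arylbut-1-ene. Cross-metathesis with crotonaldehyde (Hoveyda–Grubbs II) then gives the enal.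
2. **Step 4.**
   - Failure modes: β-H elimination toward C1 to give the styrenyl dienol, β-OH elimination, Pd–H isomerisation of **6** to the ethyl enone, or π-allyl ionisation.
   - Fallback: oxidise **6** with MnO2 to the cross-conjugated (E)-hepta-1,4-dien-3-one. Install Ar1 by Rh(I)-catalysed Hayashi–Miyaura 1,4-addition of 4-hydroxy-3-methoxyphenylboronic acid pinacol ester, which selects the unsubstituted vinyl terminus.
3. **Step 3.**
   - Failure modes: an insoluble magnesium phenoxide, some 1,4-addition, or acid-catalysed allylic transposition of **6** during isolation.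
   - Fallback: bypass **6**. Hydroborate TBS-protected 2-methoxy-4-vinylphenol and transmetalate B→Zn. Add the 2-arylethylzinc reagent 1,2 to enal **4**, oxidise the allylic alcohol with MnO2, and desilylate.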